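5 questions stand here, and I reckon them by how long D and E meet Z against how fast D.E goes back.

* the set-up with the highest amount of D.E at the outlet or at the end, in percent of the D put in ("none" if the first two lie within 2 percentage points) (south-east / north-west / east / south-west / none)
* amount of D.E at the outlet or at the end, in percent of the D put in, south-east
* amount of D.E at the outlet or at the end, in percent of the D put in, north-west
* amount of D.E at the outlet or at the end, in percent of the D put in, east
* amount of D.E at the outlet or at the end, in percent of the D put in, south-west

all flasks: E 1.00 mM; Z 0.71 µM

| charge | D | time | remark |
|---|---|---|---|
| south-east | 1.0 mM | 4.0 s | everything together in a closed stirred flask, run for 4.0 s |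
| north-west | 1.0 mM |  | one stirred flow tank at steady state, fed with the mixture as stated, mean residence time 4.0 s |
| east | 1.0 mM |  | one stirred flow tank at steady state, fed with the mixture as stated, mean residence time 20.0 s |
| south-west | 1.0 mM (fed, over 3.20 s) | 4.0 s | a stirred flask in which D is dosed at a steady rate over 3.20 s without added volume, worked up at 4.0 s |

- for D.E the E.D.E is counted in
- the stated concentrations are those of everything mixed, before any reaction; amounts are the same in each set-up
- the feed brings no volume worth counting
- run time (south-east): 4.0 s

    Z ⇌ G (K1 = 0.85, k1 = 0.020 /s)
    E + D.E ⇌ E.D.E, settled at all times (K2 = 360 /M)
    D + E + Z ⇌ D.E + Z, rate k3*[D]*[E]*[Z] forward; the back reaction follows from the equilibrium constant (K3 = 1300 /M, k3 = 7.6 × 10⁷ /M²/s)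

Z passes into G, by the forward step alone, on a time of 50.0 s, longer than either stay, so I keep Z at its charge for now. E.D.E is counted in D.E, and at the charged E its balance gives 0.36 per free D.E; I set it aside too, as a simplification of this rough reckoning.

But step 3 makes the product. With E and Z as charged, D is used at a pseudo-first-order constant of 0.0540 /s, a clock of 18.5 s. The way back has a time of its own, which I call the hand-over time: the mean time a free D.E lasts against step 3 at the charged Z, K3 over k3 and that Z, 24.1 s.

D and E are charged equally, so with these simplifications a tank obeys one line: one minus the yield, squared, over the yield, equals the clock over the stay plus the clock over the hand-over time. The two terms weigh the same at a stay equal to the hand-over time. Dropping the clock over the stay gives the balance, 42.7 %. Keeping both gives 13.8 % for north-west and 29.4 % for east. Both stays are shorter than the hand-over time, so I expect both tanks on the side of kinetic rather than thermodynamic control, below the balance, with east ahead.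

The forecast names east, with 16 % for south-east, 13.1 % for north-west, 27.3 % for east and 10.3 % for south-west, the result being “set mainly by contact time”. Its east figure stands 2.1 percentage points below mine.

The east tank gives 27.3 %, ahead of south-east at 15.9 %, north-west at 13.1 % and south-west at 10.3 %.

With the passing of Z into G struck out, east gives 29.5 %. The east stay is 0.830 of the hand-over time. South-west, left until 40.0 s, which is 1.66 hand-over times, stands at 41.3 %.

Its constants are made up; the rest is arithmetic.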